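**Assumption:** the target has no stereocentre and no hindered biaryl axis, so it is a single achiral compound and no stereocontrol is needed.

## Retrosynthetic overview

1. Echinoclathrine B ⇒ aryl C–O bond (key step): its isomer, the N-aryl hydroxamic acid, whose N–OH oxygen is moved to the only free ortho carbon by a new catalytic 1,3-oxygen transposition.
2. Hydroxamic acid ⇒ amide C–N bond: N-[2-(2-methylpyridin-4-yl)phenyl]hydroxylamine (partial reduction of the nitro-biaryl) plus 13-(acetylsulfanyl)tridecanoyl chloride.
3. Nitro-biaryl ⇒ biaryl C–C bond (supporting Suzuki coupling): 1-bromo-2-nitrobenzene plus 2-methylpyridin-4-yl pinacol boronate.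
4. Side chain ⇒ C–S bond: 13-bromotridecanoic acid plus potassium thioacetate.
5. No ring is formed; the benzene and pyridine rings are both purchased.

## Route

Step 1
Reactants: 1 13-bromotridecanoic acid; 2 potassium thioacetate
Product: 3 13-(acetylsulfanyl)tridecanoic acid
Conditions: 2 (1.5 equiv), DMF, 23 °C, 4 h; 1 M HCl work-up
Reagents that add atoms: none
Why: SN2 displacement of an unhindered primary bromide by the soft, weakly basic thioacetate anion, which leaves the free carboxylic acid untouched.

Step 2
Reactants: 4 1-bromo-2-nitrobenzene; 5 2-methyl-4-(4,4,5,5-tetramethyl-1,3,2-dioxaborolan-2-yl)pyridine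
Product: 6 2-methyl-4-(2-nitrophenyl)pyridine
Conditions: Pd(dppf)Cl2·CH2Cl2 (3 mol %), K2CO3 (2.5 equiv), 5 (1.2 equiv), 1,4-dioxane/H2O 4:1, 90 °C, N2
Reagents that add atoms: none
Why: Suzuki–Miyaura coupling in which the ortho-nitro group activates the C–Br bond for oxidative addition and the 4-pyridyl pinacol boronate transmetalates cleanly under aqueous carbonate.

Step 3
Reactants: 6 2-methyl-4-(2-nitrophenyl)pyridine; 3 13-(acetylsulfanyl)tridecanoic acid
Product: 9 13-(acetylsulfanyl)-N-hydroxy-N-[2-(2-methylpyridin-4-yl)phenyl]tridecanamide, via arylhydroxylamine 7 (not isolated), via acid chloride 8 (not isolated)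
Conditions: 6, 5% Rh/C (0.3 mol %), N2H4·H2O (1.2 equiv), THF, 0 °C, filter through Celite; then NaHCO3 (1.3 equiv) and crude 8 (1.05 equiv; from 3, (COCl)2, cat. DMF, CH2Cl2, 0→23 °C, evaporated), THF, 0 °C
Reagents that add atoms: none
Why: Rh/C–hydrazine transfer hydrogenation stops at the hydroxylamine at 0 °C, and N-acylation with an acid chloride under bicarbonate is the standard route to N-aryl-N-hydroxy amides; the rhodium is filtered off before the sulfur-containing acid chloride is added.

Step 4
Reactants: 9 13-(acetylsulfanyl)-N-hydroxy-N-[2-(2-methylpyridin-4-yl)phenyl]tridecanamide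
Product: 12 echinoclathrine B [13-(acetylsulfanyl)-N-[2-hydroxy-6-(2-methylpyridin-4-yl)phenyl]tridecanamide], via N-trifluoroacetoxy amide 10 (not isolated), via aryl trifluoroacetate 11 (not isolated)
Conditions: (CF3CO)2O (15 mol %), 4 Å MS, ClCH2CH2Cl (0.1 M), 23→45 °C; then MeOH, sat. aq NaHCO3, 23 °C, 15 min
Reagents that add atoms: none
Why: Proposed new method: an acyl-shuttle-catalysed 1,3-oxygen transposition (hydroxamic acid → 2-hydroxyanilide isomerisation) in which catalytic TFAA O-trifluoroacetylates 9 to 10, the weak N–O bond and good carboxylate leaving group allow a [3,3]-sigmatropic (or tight-ion-pair) shift of the trifluoroacetoxy group to the only unsubstituted ortho carbon, rearomatisation gives aryl trifluoroacetate 11, and this very reactive aryl ester is transacylated by the α-nucleophilic N–OH of the next molecule of 9 (the substrate pyridine acting as acyl-transfer and proton-shuttle base) to release 12 and regenerate 10, the residual 15 % of 11 being cleaved in the bicarbonate/methanol quench; the closest known reaction is the stoichiometric thermal [3,3] rearrangement of N-aryl-N,O-diacyl (or O-sulfonyl) hydroxylamines to ortho-oxygenated anilides, which has not been run as a catalytic, traceless isomerisation.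

## Compound list

1 | 13-bromotridecanoic acid | OC(=O)CCCCCCCCCCCCBr | starting material
2 | potassium thioacetate | CC(=O)[S-].[K+] | starting material
3 | 13-(acetylsulfanyl)tridecanoic acid | CC(=O)SCCCCCCCCCCCCC(=O)O | intermediate
4 | 1-bromo-2-nitrobenzene | O=[N+]([O-])c1ccccc1Br | starting material
5 | 2-methyl-4-(4,4,5,5-tetramethyl-1,3,2-dioxaborolan-2-yl)pyridine | Cc1cc(B2OC(C)(C)C(C)(C)O2)ccn1 | starting material
6 | 2-methyl-4-(2-nitrophenyl)pyridine | Cc1cc(-c2ccccc2[N+](=O)[O-])ccn1 | intermediate
7 | N-[2-(2-methylpyridin-4-yl)phenyl]hydroxylamine | Cc1cc(-c2ccccc2NO)ccn1 | intermediate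
8 | 13-(acetylsulfanyl)tridecanoyl chloride | CC(=O)SCCCCCCCCCCCCC(=O)Cl | intermediate
9 | 13-(acetylsulfanyl)-N-hydroxy-N-[2-(2-methylpyridin-4-yl)phenyl]tridecanamide | CC(=O)SCCCCCCCCCCCCC(=O)N(O)c1ccccc1-c1ccnc(C)c1 | intermediate
10 | 13-(acetylsulfanyl)-N-[2-(2-methylpyridin-4-yl)phenyl]-N-(trifluoroacetoxy)tridecanamide | CC(=O)SCCCCCCCCCCCCC(=O)N(OC(=O)C(F)(F)F)c1ccccc1-c1ccnc(C)c1 | intermediate
11 | 2-[13-(acetylsulfanyl)tridecanamido]-3-(2-methylpyridin-4-yl)phenyl trifluoroacetate | CC(=O)SCCCCCCCCCCCCC(=O)Nc1c(OC(=O)C(F)(F)F)cccc1-c1ccnc(C)c1 | intermediate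
12 | echinoclathrine B, 13-(acetylsulfanyl)-N-[2-hydroxy-6-(2-methylpyridin-4-yl)phenyl]tridecanamide | CC(=O)SCCCCCCCCCCCCC(=O)Nc1c(O)cccc1-c1ccnc(C)c1 | target

## Step count and risks

Total step count: 4 (isolated products 3, 6, 9 and 12).
Longest linear sequence: 3 steps (4 + 5 → 6 → 9 → 12); step 1 is a one-step side branch.

The three steps most likely to fail:

**Step 4 (the new isomerisation).** The N–O trifluoroacetate 10 may rearrange too slowly below 45 °C, may ionise and give para-oxygenated anilide, or the shuttle may be killed by traces of water. The fallback uses only known chemistry. It sets out from boronate 5 and acid chloride 8 (made from 3 as in step 3) and comes back to the route at 12. Suzuki–Miyaura coupling of 5 with commercial 2-amino-3-bromophenol F1 (Pd(dppf)Cl2, K2CO3, dioxane/H2O, 90 °C) gives 2-amino-3-(2-methylpyridin-4-yl)phenol F2. Schotten–Baumann acylation of F2 with 8 (NaHCO3, THF/H2O, 0 °C) is N-selective, and any O-acyl product relaxes by O→N acyl shift, so 12 is obtained directly.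

**Step 3 (partial reduction and N-acylation).** The reduction may overrun to the aniline, or the acid chloride may give O-acylated or N,O-diacylated material. The fallback sets out from 6 and 8 and comes back at 12, placing the oxygen by amide-directed C–H functionalisation instead of carrying it through from the nitro group. Full hydrogenation of 6 (H2, Pd/C, EtOH) gives 2-(2-methylpyridin-4-yl)aniline F3. Acylation with 8 (NaHCO3, THF/H2O, 0 °C) gives 13-(acetylsulfanyl)-N-[2-(2-methylpyridin-4-yl)phenyl]tridecanamide F4. Amide-directed electrophilic ortho C–H borylation with BBr3 (3 equiv, one being held by the pyridine; CH2Cl2, 23 °C) gives the chelated 13-(acetylsulfanyl)-N-[2-(dibromoboranyl)-6-(2-methylpyridin-4-yl)phenyl]tridecanamide F5. This is oxidised in the same flask (NaBO3·4H2O, THF/H2O, 0 °C, short contact to spare the thioester) to 12.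

**Step 2 (Suzuki coupling).** The 4-pyridyl boronate can protodeboronate and the pyridine can slow the catalyst. The fallback sets out from 4 and comes back at 6, replacing the boron nucleophile by an organozinc (Negishi coupling). Commercial 4-bromo-2-methylpyridine F6 undergoes Br/Mg exchange (iPrMgCl·LiCl, THF, 0 °C) and transmetalation with ZnCl2 to (2-methylpyridin-4-yl)zinc chloride F7. F7 couples with 4 (Pd2(dba)3/XPhos, THF, 50 °C) to give 6; the nitro group tolerates the organozinc.

## Further compounds

F1 | step 4 | 2-amino-3-bromophenol | Nc1c(O)cccc1Br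
F2 | step 4 | 2-amino-3-(2-methylpyridin-4-yl)phenol | Cc1cc(-c2cccc(O)c2N)ccn1
F3 | step 3 | 2-(2-methylpyridin-4-yl)aniline | Cc1cc(-c2ccccc2N)ccn1
F4 | step 3 | 13-(acetylsulfanyl)-N-[2-(2-methylpyridin-4-yl)phenyl]tridecanamide | CC(=O)SCCCCCCCCCCCCC(=O)Nc1ccccc1-c1ccnc(C)c1
F5 | step 3 | 13-(acetylsulfanyl)-N-[2-(dibromoboranyl)-6-(2-methylpyridin-4-yl)phenyl]tridecanamide | CC(=O)SCCCCCCCCCCCCC(=O)Nc1c(B(Br)Br)cccc1-c1ccnc(C)c1
F6 | step 2 | 4-bromo-2-methylpyridine | Cc1cc(Br)ccn1
F7 | step 2 | (2-methylpyridin-4-yl)zinc chloride | Cc1cc([Zn]Cl)ccn1
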